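Every percent of free monomer charged has to be booked as monomer in chains, as isomer of the product, or as free monomer still unspent. Free monomer is the limiting reagent, and initiator is not used up mole for mole: at 10.0 h in Tuesday's run the chains hold 21.0 mM of monomer, more than the 0.20 mM of initiator charged.

| flask | free monomer | initiator | temperature | remark | time |
|---|---|---|---|---|---|
| Saturday's | 12 mM | 0.20 mM | −25 °C | run made earlier |  |
| Tuesday's | 30 mM | 0.20 mM | −14 °C | run made earlier |  |
| north-east | 10 mM | 0.20 mM | −20 °C |  | 30 h |
| west | 20 mM | 0.20 mM | −20 °C |  | 20 h |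

| run | time / h | monomer in chains / % | isomer of the product / % |
|---|---|---|---|
| Saturday's | 2.00 | 24.2 | 0.5 |
| Saturday's | 4.00 | 41.4 | 6.0 |
| Saturday's | 6.00 | 47.6 | 14.8 |
| Saturday's | 8.00 | 52.4 | 22.0 |
| Saturday's | 10.0 | 54.7 | 28.1 |
| Tuesday's | 0.833 | 24.1 | 3.2 |
| Tuesday's | 1.50 | 37.4 | 10.5 |
| Tuesday's | 3.00 | 53.0 | 17.5 |
| Tuesday's | 5.00 | 64.0 | 24.1 |
| Tuesday's | 10.0 | 70.1 | 29.8 |

(standard deviation of a reading: 1 percentage point)



* which one finishes higher in share of monomer in chains in all that became monomer in chains or isomer of the product ("neither" within 2 percentage points) (north-east / west / neither)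
* share of monomer in chains in all that became monomer in chains or isomer of the product, north-east
* share of monomer in chains in all that became monomer in chains or isomer of the product, west

First entry, free monomer. Saturday's run has 17.2 % unbooked at 10.0 h, and Tuesday's run 11.9 % at 5.00 h. Read as first-order loss, these give 0.176 h⁻¹ and 0.426 h⁻¹. Interpolated to −20 °C, that is 0.263 h⁻¹, so this reckoning leaves 0.520 % in west and 0.0375 % in north-east.

Second entry, chains into isomer, taken as first order in chains. The early readings, where isomer is still small, give 0.0996 h⁻¹ in Saturday's run and 0.356 h⁻¹ in Tuesday's. The same interpolation gives 0.178 h⁻¹, hence 3.90 h: the chain clock, the half-life of monomer in chains against the forward step into isomer.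

Third entry, the closing of the books. The clock is shorter than the 20 h of west, so the end share should follow the balance of chains and isomer: thermodynamic, not kinetic, control. Tuesday's run, 5.14 of its own clocks in, stands at 70.2 %. Saturday's, 1.44 clocks in, stands at 66.1 % and is still falling. With first order both ways the charge cancels, so this reckoning says neither: one share for both flasks, under Tuesday's figure.

The forecast says west, with 61 % for north-east and 65 % for west, on the ground that “higher concentration should favour chains”.

The flask gives neither: 53.2 % for north-east and 53.7 % for west.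

    free monomer + growing radical → monomer in chains + growing radical, rate k1*[growing radical]*[free monomer] (k = 13000 M⁻¹ s⁻¹, Ea = 12.0 kJ mol⁻¹)
    initiator → 2 initiating radical (k = 0.00150 h⁻¹, Ea = 88.0 kJ mol⁻¹)
    free monomer + initiating radical → growing radical + monomer in chains (k = 25000 M⁻¹ s⁻¹, Ea = 8.00 kJ mol⁻¹)
    monomer in chains ⇌ isomer of the product (K = 0.880, k = 0.180 h⁻¹, Ea = 80.0 kJ mol⁻¹, ΔH = −67.0 kJ mol⁻¹)
    2 growing radical → dead chain (k = 2.70 × 10⁶ M⁻¹ s⁻¹, Ea = 20.0 kJ mol⁻¹)
    (constants at −20 °C)

The clock runs 5.13 times in west, yet chains keep 53.7 % of the product, because isomer of the product turns back into monomer in chains. Without that undoing, the same flask ends at 7.15 %. West read at 5.0 h, 1.28 clocks in, still shows 70.2 %, with 27.4 % of the free monomer left.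

(The numbers in the tables were generated by integration from invented constants, noise included.)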